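Assumption: positions are numbered as in 1-benzofuran (O1, C2, C3, C3a, C4–C7, C7a) and the shikimate carbons carry primes (C1′–C6′). The sense of induction of the hydrogenation catalyst in step 9 cannot be derived from structure, so the route is written for the ligand antipode that gives the (2S,3R) acid.

## Analysis of the target

The target 22 is a 2,3-dihydro-1-benzofuran (ring B: O1, C2, C3, C3a, C7a) fused to a benzene ring A (C3a, C4–C7, C7a). Its C3 carboxyl is esterified by the C5′ hydroxyl of shikimic acid (ring C, a cyclohexene). Ring A is contiguously tetrasubstituted: O1 at C7a, a free hydroxyl at C7, the (E)-acrylic acid arm at C4 and the ring fusion at C3a, so only C5 and C6 carry hydrogen; C2 bears a 3,4-dihydroxyphenyl group. There are five stereocentres. C2 (S) and C3 (R) hold the aryl and the acyl group on the same face of ring B (cis). C3′, C4′ and C5′ are those of natural shikimic acid and can be bought. The cis pair is the less stable arrangement: C3–H is benzylic, α to an ester and β to the ring oxygen, so base can epimerise it to trans or open ring B by elimination. The C2–O1 bond is a benzylic ether para to an aryl oxygen and can ionise in strong acid. Further sensitive groups are the catechol and the C7 phenol (oxidation), two α,β-unsaturated acids (reduction, conjugate addition), the allylic diol, and the secondary ester, which can migrate to O4′ under base. The difficulty is to tell four phenolic oxygens apart, to set the crowded cis pair next to the peri C4 arm in one absolute sense, and to keep it through arm installation, ester union and deprotection. The strategy rests on ring A: the oxygen at C7 and the carbon arm at C4 are para to each other and flank the furan fusion. That is the pattern obtained when a carbene carbon on a furan α-position, an alkyne and a carbonyl ligand are joined into a new benzene ring, and C4 then emerges as the only free hydroxyl of the molecule.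

## Retrosynthetic reasoning

**22 from 21.** The last operation removes only protecting groups. All of them in 21 (three methoxymethyl ethers, one isopropylidene acetal, two tert-butyl esters) are chosen to fall in one acidic step, because base would endanger the cis pair and the secondary ester, and hydrogenolysis would reduce both enoic acids.

**21 from 17 and 20.** The acyl–O5′ bond is cut. The shikimate has to arrive after the reduction of ring B, since its own C1′=C2′ bond would not survive a hydrogenation. Cutting here also lets the three cyclohexene stereocentres be bought with 18. The forward step must acylate a hindered secondary alcohol without enolising the activated acid.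

**17 from 15 and 16.** The C4–vinyl bond is cut. The acrylate has to come after the reduction for the same reason, and an aryl triflate at C4 is the handle that survives until then. The forward Heck reaction is run on the free acid: under amine base the acid is a carboxylate, whose α-hydrogen is far too weakly acidic to be removed, so neither epimerisation nor ring opening can start.

**15 from 14.** The C2–H and C3–H bonds are cut. Putting two hydrogen atoms on one face of the C2=C3 bond of a flat benzofuran sets both stereocentres at once and can only give cis. The free carboxyl is the binding point for the chiral catalyst. Everything before this point is achiral, so nothing can be lost by racemisation.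

**14 back to 10.** These are changes of functional groups on the flat, robust benzofuran.
- 14 from 13: the methyl ester is cut at the O–CH3 bond by a soft nucleophile. The C3 carbonyl is flanked by the C2 aryl group and the C4 triflate, so attack at the acyl carbon would be slow and would compete with loss of the triflate. For this reason the ester is carried as methyl from the start.
- 13 from 12 from 11: the three methyl ethers that served through the organometallic steps are exchanged for acid-labile acetals.
- 11 from 10: the single free hydroxyl at C4 becomes the triflate before the other three oxygens are unmasked, so the four phenolic oxygens never have to be told apart by reactivity.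

**10 from 9, and 9 from 6 and 7.** Ring A is taken apart at C7–C6, C5–C4 and C4–C3a. This returns a furan that already carries the C2 aryl group and the C3 ester, a carbene carbon that becomes C7 with its methoxy group, a carbonyl ligand that becomes C4 with its hydroxyl, and the two carbons of 7 that become C6 and C5. Cutting here, and not at ring B, leaves the hard substitution pattern of ring A to one step with clear rules of regiochemistry. The silyl group of 7 steers the orientation and is removed afterwards (9 to 10). The forward step must insert the alkyne in one sense, insert a carbonyl ligand, and close onto the one free furan carbon next to the carbene.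

**6 from 3.** The carbene carbon is attached at the only free α-position of the furan through the lithio compound 4 and the acyl chromate 5. This is short, so the risk of the route sits in the annulation.

**3 from 1 and 2.** The furan is cut at O1–C5 and C3–C4. The β-ketoester 1 supplies the aryl-bearing carbon, the ester-bearing carbon and the ring oxygen; 2 supplies the two unsubstituted carbons.

**20 from 19 from 18.** The cis 3′,4′-diol of 18 is tied up as an acetal and the acid as a tert-butyl ester, which leaves O5′ as the only free hydroxyl.

## Alternatives that were turned down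

**Alternative 1:** dearomative syn-arylcarbonylation of a 2,3-unsubstituted benzofuran.
- Disconnection: C2–aryl, C3–acyl and acyl–O5′ are cut together. This leads back to benzofuran A2, aryl iodide A3, carbon monoxide A4 and the alcohol 20.
- Forward key step: an arylpalladium species from A3 and a chiral zerovalent palladium catalyst adds across C2=C3 of A2. A4 inserts at C3 and 20 takes up the acyl group, giving A1.
- For it: three bonds and both stereocentres form in one step. Syn addition dictates cis. The ester is formed from an acylpalladium, so no epimerisable acid is ever activated. The sequence is much shorter.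
- Against it: under A4 the arylpalladium is expected to insert A4 before it meets the weakly binding aromatic C2=C3 bond, which would simply esterify A3 with 20. The C3–palladium intermediate can lose palladium and the C2 hydrogen under base and rearomatise. Intermolecular, enantioselective versions with a hindered secondary alcohol as third component are not secured, and the peri C4 acetal crowds C3. The acetal must later become the acrylic acid by an olefination under base with the cis ester already present.
- Comparison: Alternative 1 is stronger in step count and in how the ester bond is made. The chosen route offers separate, individually known bond formations on flat intermediates and a racemic, separable fallback for its one unproven step. In Alternative 1 every bond depends on the same event.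

**Alternative 2:** lactone-tethered photochemical arylation of a 4-aryloxycoumarin.
- Disconnection: C3–C3a is cut within a lactone that ties the C3 carboxyl to the C2 aryl ring, leading back to the 4-aryloxycoumarin A6.
- Forward key step: irradiation of Lewis-acid-bound A6 closes the aryl–O–vinyl unit by six-electron cyclisation. Hydrogen transfer in the resulting ylide restores the arene and gives the cis-fused lactone A5.
- For it: the closure is intramolecular. While the tether is in place, cis is the stable ring fusion, which the chosen route cannot claim for its open cis acid. A chiral Lewis acid could set the absolute configuration.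
- Against it: the tether leaves an oxygen on the catechol ring ortho to C2 that the target does not have. A5 must be opened against ready relactonisation, the freed phenol excised by triflation and reduction, and the cis acid then esterified with 20 by the same delicate acylation as in the chosen route. The relative configuration after hydrogen transfer and the enantiocontrol of the photoreaction both need proof, and the C4 acetal still has to become the acrylate.
- Comparison: Alternative 2 is longer after its key step than the chosen route is after its own. The chosen route never carries an extra oxygen and sets cis by syn addition of hydrogen.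

**Alternative 3:** Wolff ring contraction of a 3-diazoflavanone with shikimate capture.
- Disconnection: C3–C3a and acyl–O5′ are cut, leading back to the 3-diazochromanone A8 and the alcohol A9.
- Forward key step: visible light expels nitrogen from A8. The ring A carbon shifts from the ketone carbon to the diazo carbon, contracting the pyranone to ring B. The ketene is captured by A9 and C3 is protonated anti to the C2 aryl group, giving A7.
- For it: the ester bond and the C3 stereocentre form together from a ketene, so no activation of an epimerisable acid is needed. On this point Alternative 3 is stronger than the chosen route. C2 is set beforehand and directs C3.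
- Against it: introducing the diazo group needs enolisation at C3 of a flavanone, and that enolate opens ring B by loss of the phenoxide, which erases C2. A 1,2-shift of the C2 hydrogen in the carbene competes with aryl migration and would aromatise the pyranone. The ketene is flanked by the C2 aryl group and the peri acetal while the nucleophile is a hindered secondary alcohol. Cis selectivity rests on one substituent of a nearly flat ring and on a kinetic protonation.
- Comparison: the chosen route sets C2 and C3 together in one syn addition with no stereocentre exposed earlier. It pays for this with a separate, carefully run esterification, for which a Mitsunobu fallback without acyl activation is kept ready.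

Key step: step 3

## Route

**Step 1**
Reactants: 1 methyl 3-(3,4-dimethoxyphenyl)-3-oxopropanoate; 2 chloroacetaldehyde
Product: 3 methyl 2-(3,4-dimethoxyphenyl)furan-3-carboxylate
Conditions: 2 (50% aq.), pyridine, 50 °C
Reagents that add atoms: none
Why: Feist–Benary furan synthesis: the enolate carbon of 1 adds to the aldehyde of 2, the enol oxygen displaces chloride and the hydroxydihydrofuran loses water, which puts the aryl group on C2 and the ester on C3 and leaves both remaining furan carbons unsubstituted.

**Step 2**
Reactants: 3 methyl 2-(3,4-dimethoxyphenyl)furan-3-carboxylate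
Product: 6 pentacarbonyl{[5-(3,4-dimethoxyphenyl)-4-(methoxycarbonyl)furan-2-yl](methoxy)methylidene}chromium, via 5-lithiofuran 4 (not isolated), via lithium acylchromate 5 (not isolated)
Conditions: LiN(i-Pr)2, THF, −78 °C; Cr(CO)6, −78 → 0 °C; then Me3OBF4, CH2Cl2, 0 °C
Reagents that add atoms: chromium hexacarbonyl, O=C=[Cr](=C=O)(=C=O)(=C=O)(=C=O)=C=O; trimethyloxonium tetrafluoroborate, C[O+](C)C.F[B-](F)(F)F
Why: Fischer carbene synthesis: the hindered amide base removes the only furan α-hydrogen at low temperature without touching the ester, the furyllithium adds to a carbonyl ligand of Cr(CO)6, and the acyl chromate is O-methylated by the oxonium salt.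

**Step 3**
Reactants: 6 pentacarbonyl{[5-(3,4-dimethoxyphenyl)-4-(methoxycarbonyl)furan-2-yl](methoxy)methylidene}chromium; 7 trimethylsilylacetylene
Product: 9 methyl 2-(3,4-dimethoxyphenyl)-4-hydroxy-7-methoxy-5-(trimethylsilyl)-1-benzofuran-3-carboxylate, via arene tricarbonylchromium complex 8 (not isolated)
Conditions: 7 (2 equiv), THF, 55 °C, Ar; then air, rt
Reagents that add atoms: none
Why: Dötz benzannulation. Thermal loss of one cis carbonyl ligand from 6 opens a site for 7, which inserts into the chromium–carbene bond with its unsubstituted carbon joining the carbene carbon (C7–C6) and the silyl-bearing carbon staying on chromium; a carbonyl ligand then inserts at that carbon (C5–C4) to give a chromium-bound furyl vinylketene. Ring A closes by a thermal six-electron electrocyclisation of this dienylketene in which the ketene carbon bonds to the furan β-carbon next to the carbene-bearing carbon (C4–C3a), and the 3a-H dienone tautomerises to the phenol, first held as the Cr(CO)3 complex 8 and freed by air. The closest known reaction type is the benzannulation of furan-2-yl(alkoxy)carbene chromium complexes with terminal alkynes to 4-hydroxy-7-alkoxybenzofurans. No stereocentre is formed. The step needs regiocontrol of the alkyne, which the bulk of SiMe3 secures by placing it next to the new hydroxyl and away from the carbene substituents, and it needs a single site of closure, which the substrate secures because the carbene-bearing furan carbon has only one carbon neighbour, the other being O1. Carbonyl insertion rather than five-ring formation is favoured by the alkoxy carbene, the electron-poor heteroaryl group and the donor solvent. A 1,3-shift of silicon from C5 to the C4 oxygen at the dienone stage would only give the O-silyl isomer, which step 4 converts into the same phenol 10.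

**Step 4**
Reactants: 9 methyl 2-(3,4-dimethoxyphenyl)-4-hydroxy-7-methoxy-5-(trimethylsilyl)-1-benzofuran-3-carboxylate
Product: 10 methyl 2-(3,4-dimethoxyphenyl)-4-hydroxy-7-methoxy-1-benzofuran-3-carboxylate
Conditions: CF3CO2H, CH2Cl2, 0 °C → rt
Reagents that add atoms: none
Why: Acid ipso-protodesilylation: C5 is ortho to the C4 hydroxyl and para to O1, so protonation at the silicon-bearing carbon and loss of the silyl group should be fast, while the methyl ester and methyl ethers are inert.

**Step 5**
Reactants: 10 methyl 2-(3,4-dimethoxyphenyl)-4-hydroxy-7-methoxy-1-benzofuran-3-carboxylate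
Product: 11 methyl 2-(3,4-dimethoxyphenyl)-7-methoxy-4-{[(trifluoromethyl)sulfonyl]oxy}-1-benzofuran-3-carboxylate
Conditions: Tf2O, pyridine, CH2Cl2, 0 °C
Reagents that add atoms: trifluoromethanesulfonic anhydride, O=S(=O)(OS(=O)(=O)C(F)(F)F)C(F)(F)F
Why: O-sulfonylation of the only free phenol; the C4 oxygen is fixed as the future coupling site before any other oxygen is unmasked.

**Step 6**
Reactants: 11 methyl 2-(3,4-dimethoxyphenyl)-7-methoxy-4-{[(trifluoromethyl)sulfonyl]oxy}-1-benzofuran-3-carboxylate
Product: 12 methyl 2-(3,4-dihydroxyphenyl)-7-hydroxy-4-{[(trifluoromethyl)sulfonyl]oxy}-1-benzofuran-3-carboxylate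
Conditions: BBr3 (6 equiv), CH2Cl2, −78 → 0 °C; then H2O
Reagents that add atoms: none
Why: Lewis-acid demethylation of the three aryl methyl ethers through aryloxyboron species; an aryl triflate is inert to BBr3 and the hindered conjugated methyl ester reacts much more slowly at 0 °C.

**Step 7**
Reactants: 12 methyl 2-(3,4-dihydroxyphenyl)-7-hydroxy-4-{[(trifluoromethyl)sulfonyl]oxy}-1-benzofuran-3-carboxylate
Product: 13 methyl 2-[3,4-bis(methoxymethoxy)phenyl]-7-(methoxymethoxy)-4-{[(trifluoromethyl)sulfonyl]oxy}-1-benzofuran-3-carboxylate
Conditions: MOMCl (4.5 equiv), i-Pr2NEt, CH2Cl2, 0 °C → rt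
Reagents that add atoms: chloromethyl methyl ether, COCCl
Why: O-alkylation of the three phenols under amine base, which neither the triflate nor the ester notices; the acetals survive every later step and fall with acid at the end.

**Step 8**
Reactants: 13 methyl 2-[3,4-bis(methoxymethoxy)phenyl]-7-(methoxymethoxy)-4-{[(trifluoromethyl)sulfonyl]oxy}-1-benzofuran-3-carboxylate
Product: 14 2-[3,4-bis(methoxymethoxy)phenyl]-7-(methoxymethoxy)-4-{[(trifluoromethyl)sulfonyl]oxy}-1-benzofuran-3-carboxylic acid
Conditions: LiI (8 equiv), pyridine, 110 °C; then cold 0.5 M HCl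
Reagents that add atoms: none
Why: SN2 dealkylation of a hindered methyl ester by iodide, the methyl group ending on pyridine: attack is at the open methyl carbon, so crowding at the C3 carbonyl does not matter, and neither iodide nor pyridine attacks the sulfonyl sulfur of the triflate as hydroxide would.

**Step 9**
Reactants: 14 2-[3,4-bis(methoxymethoxy)phenyl]-7-(methoxymethoxy)-4-{[(trifluoromethyl)sulfonyl]oxy}-1-benzofuran-3-carboxylic acid
Product: 15 (2S,3R)-2-[3,4-bis(methoxymethoxy)phenyl]-7-(methoxymethoxy)-4-{[(trifluoromethyl)sulfonyl]oxy}-2,3-dihydro-1-benzofuran-3-carboxylic acid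
Conditions: enantiopure Ru(OAc)2(SEGPHOS) (5 mol %), H2 (80 bar), Et3N (1 equiv), MeOH, 50 °C; then cold aq. KHSO4
Reagents that add atoms: none
Why: Proposed new method: the carboxylate of 14 should bind the divalent ruthenium centre and hold the neighbouring C2=C3 bond, a tetrasubstituted β-aryloxy acrylate with little furan aromaticity, in the chiral pocket; hydride transfer to C3 and protonolysis of the C2–Ru bond with retention amount to syn addition of H2 on one face, so C2 and C3 are set together as the cis pair and the diphosphine antipode decides the absolute sense; the closest known reaction types are the Ru(OAc)2(diphosphine)-catalysed asymmetric hydrogenation of acyclic tetrasubstituted α,β-unsaturated carboxylic acids and the homogeneous asymmetric hydrogenation of 2- or 3-monosubstituted benzofurans.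

**Step 10**
Reactants: 15 (2S,3R)-2-[3,4-bis(methoxymethoxy)phenyl]-7-(methoxymethoxy)-4-{[(trifluoromethyl)sulfonyl]oxy}-2,3-dihydro-1-benzofuran-3-carboxylic acid; 16 tert-butyl acrylate
Product: 17 (2S,3R)-2-[3,4-bis(methoxymethoxy)phenyl]-4-[(E)-3-tert-butoxy-3-oxoprop-1-en-1-yl]-7-(methoxymethoxy)-2,3-dihydro-1-benzofuran-3-carboxylic acid
Conditions: Pd(OAc)2 (10 mol %), dppp (12 mol %), Et3N (3 equiv), 16 (3 equiv), DMF, 80 °C
Reagents that add atoms: none
Why: Heck–Mizoroki coupling of an aryl triflate with an acrylate; syn insertion and syn β-hydride elimination give the E alkene, and because C3 carries a carboxylate under the amine base its α-hydrogen cannot be removed, so the cis pair should be kept.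

**Step 11**
Reactants: 18 shikimic acid
Product: 19 3,4-O-isopropylidene shikimic acid
Conditions: 2,2-dimethoxypropane, CSA (cat.), acetone, rt
Reagents that add atoms: 2,2-dimethoxypropane, COC(C)(C)OC
Why: Acid-catalysed transacetalisation; only the cis 3′,4′-diol can close a five-membered acetal, which leaves the trans O5′ hydroxyl free.

**Step 12**
Reactants: 19 3,4-O-isopropylidene shikimic acid
Product: 20 tert-butyl 3,4-O-isopropylidene shikimate
Conditions: tert-butyl 2,2,2-trichloroacetimidate (2 equiv), CH2Cl2/cyclohexane, rt
Reagents that add atoms: tert-butyl 2,2,2-trichloroacetimidate, CC(C)(C)OC(=N)C(Cl)(Cl)Cl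
Why: The carboxylic acid protonates the imidate and is tert-butylated by it without added acid, conditions under which a secondary alcohol and the acetal do not react.

**Step 13**
Reactants: 17 (2S,3R)-2-[3,4-bis(methoxymethoxy)phenyl]-4-[(E)-3-tert-butoxy-3-oxoprop-1-en-1-yl]-7-(methoxymethoxy)-2,3-dihydro-1-benzofuran-3-carboxylic acid; 20 tert-butyl 3,4-O-isopropylidene shikimate
Product: 21 tert-butyl 5-O-{(2S,3R)-2-[3,4-bis(methoxymethoxy)phenyl]-4-[(E)-3-tert-butoxy-3-oxoprop-1-en-1-yl]-7-(methoxymethoxy)-2,3-dihydro-1-benzofuran-3-carbonyl}-3,4-O-isopropylidene shikimate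
Conditions: EDC·HCl (1.5 equiv), DMAP (0.2 equiv), CH2Cl2, 0 °C → rt
Reagents that add atoms: none
Why: Steglich esterification: 17 has one free acid and 20 one free hydroxyl, and the low temperature, the catalytic amount of DMAP and the absence of a stronger base are meant to let acyl transfer outrun enolisation of the activated acid at C3.

**Step 14**
Reactants: 21 tert-butyl 5-O-{(2S,3R)-2-[3,4-bis(methoxymethoxy)phenyl]-4-[(E)-3-tert-butoxy-3-oxoprop-1-en-1-yl]-7-(methoxymethoxy)-2,3-dihydro-1-benzofuran-3-carbonyl}-3,4-O-isopropylidene shikimate
Product: 22 5-O-{(2S,3R)-4-[(E)-2-carboxyethenyl]-2-(3,4-dihydroxyphenyl)-7-hydroxy-2,3-dihydro-1-benzofuran-3-carbonyl}shikimic acid (CNP0312618.1)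
Conditions: CF3CO2H/CH2Cl2/H2O (5:5:1), 1,3-dimethoxybenzene (scavenger), 0 °C → rt
Reagents that add atoms: none
Why: Acidolysis removes the three aryl methoxymethyl ethers, the isopropylidene acetal and both tert-butyl esters in one operation; acid, unlike base, does not enolise C3 or move the secondary ester, and the scavenger takes up the cations released.

## Compound list

1 | methyl 3-(3,4-dimethoxyphenyl)-3-oxopropanoate | COC(=O)CC(=O)c1ccc(OC)c(OC)c1 | starting material
2 | chloroacetaldehyde | ClCC=O | starting material
3 | methyl 2-(3,4-dimethoxyphenyl)furan-3-carboxylate | COC(=O)c1ccoc1-c1ccc(OC)c(OC)c1 | intermediate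
4 | methyl 2-(3,4-dimethoxyphenyl)-5-lithiofuran-3-carboxylate | COC(=O)c1cc([Li])oc1-c1ccc(OC)c(OC)c1 | intermediate (not isolated)
5 | lithium pentacarbonyl{[5-(3,4-dimethoxyphenyl)-4-(methoxycarbonyl)furan-2-yl]carbonyl}chromate | [Li+].[O-]C(=[Cr](=C=O)(=C=O)(=C=O)(=C=O)=C=O)c1cc(C(=O)OC)c(-c2ccc(OC)c(OC)c2)o1 | intermediate (not isolated)
6 | pentacarbonyl{[5-(3,4-dimethoxyphenyl)-4-(methoxycarbonyl)furan-2-yl](methoxy)methylidene}chromium | COC(=[Cr](=C=O)(=C=O)(=C=O)(=C=O)=C=O)c1cc(C(=O)OC)c(-c2ccc(OC)c(OC)c2)o1 | intermediate (key-step precursor)
7 | trimethylsilylacetylene | C#C[Si](C)(C)C | starting material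
8 | tricarbonylchromium complex of 9, chromium η6-bound to ring A (the dot stands for the η6 bond) | COC(=O)c1c(-c2ccc(OC)c(OC)c2)oc2c(OC)cc([Si](C)(C)C)c(O)c12.[Cr](=C=O)(=C=O)=C=O | intermediate (not isolated)
9 | methyl 2-(3,4-dimethoxyphenyl)-4-hydroxy-7-methoxy-5-(trimethylsilyl)-1-benzofuran-3-carboxylate | COC(=O)c1c(-c2ccc(OC)c(OC)c2)oc2c(OC)cc([Si](C)(C)C)c(O)c12 | intermediate (key-step product)
10 | methyl 2-(3,4-dimethoxyphenyl)-4-hydroxy-7-methoxy-1-benzofuran-3-carboxylate | COC(=O)c1c(-c2ccc(OC)c(OC)c2)oc2c(OC)ccc(O)c12 | intermediate
11 | methyl 2-(3,4-dimethoxyphenyl)-7-methoxy-4-{[(trifluoromethyl)sulfonyl]oxy}-1-benzofuran-3-carboxylate | COC(=O)c1c(-c2ccc(OC)c(OC)c2)oc2c(OC)ccc(OS(=O)(=O)C(F)(F)F)c12 | intermediate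
12 | methyl 2-(3,4-dihydroxyphenyl)-7-hydroxy-4-{[(trifluoromethyl)sulfonyl]oxy}-1-benzofuran-3-carboxylate | COC(=O)c1c(-c2ccc(O)c(O)c2)oc2c(O)ccc(OS(=O)(=O)C(F)(F)F)c12 | intermediate
13 | methyl 2-[3,4-bis(methoxymethoxy)phenyl]-7-(methoxymethoxy)-4-{[(trifluoromethyl)sulfonyl]oxy}-1-benzofuran-3-carboxylate | COC(=O)c1c(-c2ccc(OCOC)c(OCOC)c2)oc2c(OCOC)ccc(OS(=O)(=O)C(F)(F)F)c12 | intermediate
14 | 2-[3,4-bis(methoxymethoxy)phenyl]-7-(methoxymethoxy)-4-{[(trifluoromethyl)sulfonyl]oxy}-1-benzofuran-3-carboxylic acid | OC(=O)c1c(-c2ccc(OCOC)c(OCOC)c2)oc2c(OCOC)ccc(OS(=O)(=O)C(F)(F)F)c12 | intermediate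
15 | (2S,3R)-2-[3,4-bis(methoxymethoxy)phenyl]-7-(methoxymethoxy)-4-{[(trifluoromethyl)sulfonyl]oxy}-2,3-dihydro-1-benzofuran-3-carboxylic acid (cis) | O=S(=O)(Oc1ccc(OCOC)c2c1[C@@H](C(=O)O)[C@@H](c1ccc(OCOC)c(OCOC)c1)O2)C(F)(F)F | intermediate
16 | tert-butyl acrylate | C=CC(=O)OC(C)(C)C | starting material
17 | (2S,3R)-2-[3,4-bis(methoxymethoxy)phenyl]-4-[(E)-3-tert-butoxy-3-oxoprop-1-en-1-yl]-7-(methoxymethoxy)-2,3-dihydro-1-benzofuran-3-carboxylic acid (cis) | CC(C)(C)OC(=O)/C=C/c1ccc(OCOC)c2c1[C@@H](C(=O)O)[C@@H](c1ccc(OCOC)c(OCOC)c1)O2 | intermediate
18 | shikimic acid | O[C@@H]1CC(C(=O)O)=C[C@@H](O)[C@H]1O | starting material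
19 | 3,4-O-isopropylidene shikimic acid | O[C@@H]1CC(C(=O)O)=C[C@H]2OC(C)(C)O[C@@H]12 | intermediate
20 | tert-butyl 3,4-O-isopropylidene shikimate | O[C@@H]1CC(C(=O)OC(C)(C)C)=C[C@H]2OC(C)(C)O[C@@H]12 | intermediate
21 | tert-butyl 5-O-{(2S,3R)-2-[3,4-bis(methoxymethoxy)phenyl]-4-[(E)-3-tert-butoxy-3-oxoprop-1-en-1-yl]-7-(methoxymethoxy)-2,3-dihydro-1-benzofuran-3-carbonyl}-3,4-O-isopropylidene shikimate | CC(C)(C)OC(=O)/C=C/c1ccc(OCOC)c2c1[C@@H](C(=O)O[C@@H]1CC(C(=O)OC(C)(C)C)=C[C@H]3OC(C)(C)O[C@@H]13)[C@@H](c1ccc(OCOC)c(OCOC)c1)O2 | intermediate
22 | 5-O-{(2S,3R)-4-[(E)-2-carboxyethenyl]-2-(3,4-dihydroxyphenyl)-7-hydroxy-2,3-dihydro-1-benzofuran-3-carbonyl}shikimic acid (CNP0312618.1) | O=C(O)/C=C/c1ccc(O)c2c1[C@@H](C(=O)O[C@@H]1CC(C(=O)O)=C[C@@H](O)[C@H]1O)[C@@H](c1ccc(O)c(O)c1)O2 | target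

## Step count and least certain steps

Total: 14 steps. Longest linear sequence: 12 steps (steps 1–10, 13 and 14, from 1 to 22). The shikimate branch has 2 steps (11 and 12) before the union.

**Step 9 (asymmetric hydrogenation, the one step beyond known chemistry).** The fully substituted, partly aromatic C2=C3 bond may fail to bind to the ruthenium carboxylate, so that hydrogen is not taken up, or it may bind with poor discrimination of its two faces. The crowding by the C2 aryl group and the peri triflate works against both. Fallback, from 14: hydrogenation over a heterogeneous catalyst (H2, Rh/Al2O3 or Pd/C, EtOAc–AcOH, no base, so that the triflate is kept) adds both hydrogens from the catalyst surface and should give the racemic cis acid, that is 15 together with its enantiomer, the (2R,3S) acid F1. The racemate is taken through step 10, which gives 17 and its enantiomer F2, and through step 13, where the single enantiomer 20 turns the pair into 21 and its (2R,3S) diastereomer F3. These are separated by chromatography and the route is rejoined at 21.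

**Step 3 (key step).** The sequence may stop at a silyl-stabilised vinylketene that does not cyclise. Insertion may also proceed without a carbonyl ligand and close a five-membered ring onto the furan. The ester next to the closure site may chelate chromium and slow the loss of the carbonyl ligand. Fallback (ring expansion of a cyclobutenone, without chromium or silicon), from 3: the lithio compound 4 is added at −78 °C to cyclobut-3-ene-1,2-dione, a known but sensitive reagent that has to be prepared separately. The lithium alkoxide F4 is O-methylated in the same flask with MeOTf to the 4-furyl-4-methoxycyclobutenone F5, and F5 is heated in toluene at 110 °C. Conrotatory opening with the methoxy group turning outward gives the same furyl vinylketene in metal-free form, which closes onto the furan and tautomerises to 10. The route is rejoined at 10, and steps 2 to 4 are then not needed.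

**Step 2 (carbene complex).** The lithiated ester may condense with itself while the mixture warms to dissolve Cr(CO)6, or metalation may be incomplete. Fallback (nucleophilic chromium, electrophilic furan), from 3: Vilsmeier–Haack formylation (POCl3, DMF) at the free α-position gives the aldehyde F6. Pinnick oxidation (NaClO2, NaH2PO4, 2-methyl-2-butene) gives the acid F7, and (COCl)2 with catalytic DMF gives the acid chloride F8. Acylation of K2Cr(CO)5 (from Cr(CO)6 and potassium graphite, KC8) gives the potassium acylchromate F9. O-Methylation with Me3OBF4 gives 6, where the route is rejoined.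

**Step 13 (ester union).** The activated acyl species may enolise or pass through a ketene at C3, which would scramble the cis pair towards trans or expel the ring oxygen. Slow acyl transfer between two hindered partners gives this more time. Fallback (the bond is made at the alkyl carbon instead of the acyl carbon), from 20: Mitsunobu inversion (4-nitrobenzoic acid, PPh3, DIAD, THF) gives the 5′-epi 4-nitrobenzoate F10, and methanolysis (K2CO3, MeOH) gives the 5′-epi alcohol F11. A second Mitsunobu reaction of F11 with the acid 17 (PPh3, DIAD, toluene, 0 °C) lets the carboxylate displace the activated O5′ with inversion. This gives 21 without ever activating the acyl carbon, and the route is rejoined at 21.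

**Step 14 (global deprotection).** In strong protic acid the benzylic C2–O1 bond may ionise and reclose, which would erode the cis pair. The released methoxymethyl and tert-butyl cations may attack the free catechol ring, and the allylic diol may dehydrate. Fallback (silyl transfer instead of protic acidolysis, in two stages), from 21: TMSOTf and 2,2′-bipyridyl in CH2Cl2 at 0 °C, then water, should convert the aryl methoxymethyl ethers and the tert-butyl esters into silyl ethers and silyl esters that hydrolyse on work-up. This gives the 3′,4′-O-isopropylidene derivative of the target, F12. The acetal is then hydrolysed with 80% aqueous acetic acid at 40 °C to 22.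

## Further compounds

F1 | step 9 | (2R,3S)-2-[3,4-bis(methoxymethoxy)phenyl]-7-(methoxymethoxy)-4-{[(trifluoromethyl)sulfonyl]oxy}-2,3-dihydro-1-benzofuran-3-carboxylic acid (enantiomer of 15) | O=S(=O)(Oc1ccc(OCOC)c2c1[C@H](C(=O)O)[C@H](c1ccc(OCOC)c(OCOC)c1)O2)C(F)(F)F
F2 | step 9 | (2R,3S)-2-[3,4-bis(methoxymethoxy)phenyl]-4-[(E)-3-tert-butoxy-3-oxoprop-1-en-1-yl]-7-(methoxymethoxy)-2,3-dihydro-1-benzofuran-3-carboxylic acid (enantiomer of 17) | CC(C)(C)OC(=O)/C=C/c1ccc(OCOC)c2c1[C@H](C(=O)O)[C@H](c1ccc(OCOC)c(OCOC)c1)O2
F3 | step 9 | (2R,3S) diastereomer of 21 | CC(C)(C)OC(=O)/C=C/c1ccc(OCOC)c2c1[C@H](C(=O)O[C@@H]1CC(C(=O)OC(C)(C)C)=C[C@H]3OC(C)(C)O[C@@H]13)[C@H](c1ccc(OCOC)c(OCOC)c1)O2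
F4 | step 3 | lithium 1-[5-(3,4-dimethoxyphenyl)-4-(methoxycarbonyl)furan-2-yl]-4-oxocyclobut-2-en-1-olate (racemic) | [Li+].[O-]C1(C=CC1=O)c1cc(C(=O)OC)c(-c2ccc(OC)c(OC)c2)o1
F5 | step 3 | methyl 2-(3,4-dimethoxyphenyl)-5-(1-methoxy-4-oxocyclobut-2-en-1-yl)furan-3-carboxylate (racemic) | COC(=O)c1cc(C2(OC)C=CC2=O)oc1-c1ccc(OC)c(OC)c1
F6 | step 2 | methyl 2-(3,4-dimethoxyphenyl)-5-formylfuran-3-carboxylate | COC(=O)c1cc(C=O)oc1-c1ccc(OC)c(OC)c1
F7 | step 2 | 5-(3,4-dimethoxyphenyl)-4-(methoxycarbonyl)furan-2-carboxylic acid | COC(=O)c1cc(C(=O)O)oc1-c1ccc(OC)c(OC)c1
F8 | step 2 | methyl 5-(chlorocarbonyl)-2-(3,4-dimethoxyphenyl)furan-3-carboxylate | COC(=O)c1cc(C(=O)Cl)oc1-c1ccc(OC)c(OC)c1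
F9 | step 2 | potassium pentacarbonyl{[5-(3,4-dimethoxyphenyl)-4-(methoxycarbonyl)furan-2-yl]carbonyl}chromate | [K+].[O-]C(=[Cr](=C=O)(=C=O)(=C=O)(=C=O)=C=O)c1cc(C(=O)OC)c(-c2ccc(OC)c(OC)c2)o1
F10 | step 13 | tert-butyl 3,4-O-isopropylidene-5-O-(4-nitrobenzoyl)-5-epi-shikimate | O=C(O[C@H]1CC(C(=O)OC(C)(C)C)=C[C@H]2OC(C)(C)O[C@@H]12)c1ccc([N+](=O)[O-])cc1
F11 | step 13 | tert-butyl 3,4-O-isopropylidene-5-epi-shikimate | O[C@H]1CC(C(=O)OC(C)(C)C)=C[C@H]2OC(C)(C)O[C@@H]12
F12 | step 14 | 5-O-{(2S,3R)-4-[(E)-2-carboxyethenyl]-2-(3,4-dihydroxyphenyl)-7-hydroxy-2,3-dihydro-1-benzofuran-3-carbonyl}-3,4-O-isopropylidene shikimic acid | O=C(O)/C=C/c1ccc(O)c2c1[C@@H](C(=O)O[C@@H]1CC(C(=O)O)=C[C@H]3OC(C)(C)O[C@@H]13)[C@@H](c1ccc(O)c(O)c1)O2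
A1 | alternative 1 | cis-2-aryl-2,3-dihydrobenzofuran-3-carboxylic shikimate ester carrying a 1,3-dioxolane at C4 (tert-butyl ester, acetonide, three methoxymethyl ethers) | O1CCOC1c1ccc(OCOC)c2c1[C@@H](C(=O)O[C@@H]1CC(C(=O)OC(C)(C)C)=C[C@@H](O3)[C@H]1OC3(C)C)[C@@H](c1ccc(OCOC)c(OCOC)c1)O2
A2 | alternative 1 | 2-[7-(methoxymethoxy)-1-benzofuran-4-yl]-1,3-dioxolane | COCOc1ccc(C2OCCO2)c2ccoc12
A3 | alternative 1 | 4-iodo-1,2-bis(methoxymethoxy)benzene | COCOc1ccc(I)cc1OCOC
A4 | alternative 1 | carbon monoxide | [C-]#[O+]
A5 | alternative 2 | cis-fused dihydrocoumestan lactone carrying the C4 dioxolane and three methoxymethyl ethers, C2 and C3 configured as in 22 | O1CCOC1c1ccc(OCOC)c2c1[C@H]3C(=O)Oc4cc(OCOC)c(OCOC)cc4[C@H]3O2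
A6 | alternative 2 | 4-[5-(1,3-dioxolan-2-yl)-2-(methoxymethoxy)phenoxy]-6,7-bis(methoxymethoxy)-2H-chromen-2-one | O=C1C=C(Oc2cc(C3OCCO3)ccc2OCOC)c2cc(OCOC)c(OCOC)cc2O1
A7 | alternative 3 | cis-2-aryl-2,3-dihydrobenzofuran-3-carboxylic shikimate ester carrying a dimethyl acetal at C4 (allyl ester, acetonide, three methoxymethyl ethers) | COC(OC)c1ccc(OCOC)c2c1[C@@H](C(=O)O[C@@H]1CC(C(=O)OCC=C)=C[C@@H](O3)[C@H]1OC3(C)C)[C@@H](c1ccc(OCOC)c(OCOC)c1)O2
A8 | alternative 3 | (2R)-2-[3,4-bis(methoxymethoxy)phenyl]-3-diazo-5-(dimethoxymethyl)-8-(methoxymethoxy)-2,3-dihydro-4H-chromen-4-one | COC(OC)c1ccc(OCOC)c2c1C(=O)C(=[N+]=[N-])[C@@H](c1ccc(OCOC)c(OCOC)c1)O2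
A9 | alternative 3 | allyl 3,4-O-isopropylidene shikimate | O[C@@H]1CC(C(=O)OCC=C)=C[C@H]2OC(C)(C)O[C@@H]12
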